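If each product costs the catalyst one turn of its round, a flask can be reckoned by counting turns before any model is fitted. This flask holds substrate, reagent and free catalyst, and we look at it when 30% of the substrate is converted.

| setting | beta | zeta | eta | flask |
|---|---|---|---|---|
| substrate | 20 mM | 20 mM | 40 mM | 20 mM |
| reagent | 18 mM | 72 mM | 36 mM | 36.0 mM |
| free catalyst | 1 mM | 1 mM | 1 mM | 1.0 mM |
| remark | run made earlier | run made earlier | run made earlier |  |

| run | time / min | product / % | substrate / % |
|---|---|---|---|
| beta | 2.00 | 3.2 | 94.6 |
| beta | 4.00 | 9.1 | 90.7 |
| beta | 6.00 | 13.3 | 87.6 |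
| beta | 8.00 | 13.9 | 82.4 |
| beta | 10.0 | 18.1 | 80.1 |
| beta | 12.0 | 23.5 | 76.1 |
| beta | 15.0 | 26.7 | 72.5 |
| zeta | 2.00 | 1.4 | 92.7 |
| zeta | 4.00 | 9.7 | 88.9 |
| zeta | 6.00 | 13.1 | 81.3 |
| zeta | 8.00 | 17.9 | 78.5 |
| zeta | 10.0 | 23.1 | 74.5 |
| zeta | 12.0 | 25.5 | 72.6 |
| zeta | 15.0 | 31.3 | 65.2 |
| eta | 3.00 | 5.0 | 93.8 |
| eta | 6.00 | 8.9 | 90.7 |
| eta | 8.00 | 10.2 | 87.2 |
| eta | 12.0 | 15.3 | 84.7 |
| eta | 15.0 | 17.0 | 81.1 |

(readings scatter by 1 percentage point)



- apparent order in reagent when 30% of the substrate are converted (percent change of the rate of making product for one percent more reagent charged)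

By then the substrate converted per catalyst charged, a turnover number counted on substrate lost and not on product, is 6.00.

Two chemists dispute the order in reagent. The first says every turn waits for a reagent to arrive, so turn time follows one over reagent and the order is 1. The second says most of a turn passes without reagent, and the runs give her numbers. Count as converted the mean of product and substrate lost at 15.0 min: a turn then lasts 2.77 min in beta and 2.27 min in zeta, though zeta has 4.00 times the reagent.

My own reckoning splits the turn into a fixed part and a waiting part that follows one over reagent. Beta holds half the flask's reagent charge and zeta twice that charge, so at the full charge the wait is 0.332 min and the fixed part 2.10 min. The first view holds where the wait passes the fixed part, below 15.8% of the flask's charge. Taking one reagent per turn, 83.3% of the reagent remains at the look point, and the wait grows to 0.399 min. The order is the wait's share of the turn, 0.159, a rough figure with readings that scatter by 1 percentage point.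

The forecast takes the second side with 0.18, saying the small gain from reagent “suggests saturation”.

The simulation gives 0.21, somewhat above my 0.159.

    catalyst intermediate C → free catalyst + product (k = 2.50 min⁻¹)
    reagent + free catalyst ⇌ catalyst intermediate A (K = 64.0 M⁻¹, k = 4200 M⁻¹ min⁻¹)
    catalyst intermediate A ⇌ by-product + catalyst intermediate B (K = 0.0150 M, k = 2.20 min⁻¹)
    substrate + catalyst intermediate B → catalyst intermediate C (k = 79.0 M⁻¹ min⁻¹)
    substrate + catalyst intermediate C → spent catalyst (k = 5.30 M⁻¹ min⁻¹)

At 4.53 min, catalyst intermediate C in this flask goes to free catalyst and product 27 times for each time it reacts with substrate to spent catalyst, and at that ratio a count of 6.00 turns comes to about 22.2% of the catalyst. In this flask at 13.7 min, when 30% of the substrate is converted, spent catalyst stands at 19.6% of the catalyst. With twice the free catalyst, each catalyst needs half the turns, 3.00, and the time to that conversion changes by the factor 0.483.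

(The runs are simulated for substances that don't exist, noise included.)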